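The synthesis forms the two C–Br bonds of ring B (C4'–Br and C2'–Br) last. Ring B carries bromine para and ortho to its ether oxygen at C1', which is where a phenyl ether brominates on its own. Ring A has bromine at C3 and C6 but none at C4 or C5, the positions para to its oxygens, and direct bromination would not give that pattern. Ring A is therefore built complete from a 1,4-dibromoarene, and its C1 hydroxyl is masked as an acetate. The precursor, 3,6-dibromo-2-phenoxyphenyl acetate, then takes up both ring B bromines in one operation. Methanolysis releases the phenol.

Key step: step 5

Remark: the target has no stereocentre, and the diaryl ether axis is taken to rotate freely at room temperature, so no stereochemical control is needed.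

Step 1
Reactants: 1 1,4-dibromo-2-fluorobenzene
Product: 3 3,6-dibromo-2-fluorobenzaldehyde, via aryllithium 2 (not isolated)
Conditions: LiN(iPr)2 (1.05 equiv), THF, −78 °C, 45 min; DMF (1.5 equiv), −78 °C; 1 M HCl
Reagents that add atoms: DMF, CN(C)C=O; lithium diisopropylamide, [Li]N(C(C)C)C(C)C (its lithium stays only in 2)
Why: Directed ortho-metalation followed by formylation of the aryllithium with a formamide: the C3–H of 1 is flanked by F and Br and is the most acidic on the ring, an amide base does not trigger Br/Li exchange, and at −78 °C the anion should live long enough to add to DMF, whose tetrahedral adduct collapses to the aldehyde only on acidic quench.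

Step 2
Reactants: 3 3,6-dibromo-2-fluorobenzaldehyde; 4 phenol
Product: 5 3,6-dibromo-2-phenoxybenzaldehyde
Conditions: 4 (1.0 equiv), K2CO3 (1.5 equiv), DMF, 80 °C
Reagents that add atoms: none
Why: Nucleophilic aromatic substitution by addition–elimination: the formyl group ortho to C2 stabilises the Meisenheimer adduct, and fluoride leaves far better than the C6 bromide in this mechanism, so one equivalent of phenoxide should replace fluorine only.

Step 3
Reactants: 5 3,6-dibromo-2-phenoxybenzaldehyde
Product: 7 3,6-dibromo-2-phenoxyphenol, via aryl formate 6 (not isolated)
Conditions: mCPBA (1.5 equiv), CH2Cl2, 0 °C to 40 °C; aq. Na2S2O3 wash; then MeOH, HCl (cat.), rt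
Reagents that add atoms: mCPBA, OOC(=O)c1cccc(Cl)c1
Why: Baeyer–Villiger oxidation of an aryl aldehyde (Dakin-type outcome): in the Criegee adduct the aryl group, helped by the ortho phenoxy donor and by relief of crowding at the doubly ortho-substituted C1, should migrate to oxygen, and the labile aryl formate is then cleaved by acid-catalysed transesterification with methanol.

Step 4
Reactants: 7 3,6-dibromo-2-phenoxyphenol
Product: 8 3,6-dibromo-2-phenoxyphenyl acetate
Conditions: Ac2O (1.5 equiv), DMAP (5 mol %), pyridine, rt
Reagents that add atoms: acetic anhydride, CC(=O)OC(C)=O
Why: DMAP-catalysed O-acylation of a phenol tolerates the two ortho substituents and converts the strongly activating hydroxyl of ring A into a weakly donating acyloxy group ahead of the bromination.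

Step 5
Reactants: 8 3,6-dibromo-2-phenoxyphenyl acetate
Product: 10 3,6-dibromo-2-(2,4-dibromophenoxy)phenyl acetate, via monobromide 9 (not isolated)
Conditions: Br2 (2.05 equiv, two portions), FeBr3 (5 mol %), anhydrous CH2Cl2, 0 °C to rt, dark, N2 sweep; aq. NaHSO3
Reagents that add atoms: bromine, BrBr
Why: Each C–Br bond forms by electrophilic aromatic substitution, in which FeBr3-polarised Br2 attacks ring B to give an arenium ion stabilised by the lone pair of the ether oxygen, and HBr is then lost. The closest known reaction type is the stepwise para-then-ortho halogenation of aryl phenyl ethers and anisoles with Br2 under mild Lewis acid catalysis. No ring closes and no stereocentre forms. The step needs ring B to react in preference to C4 and C5 of ring A, and three features of the substrate secure this: ring A bears two bromines, its C1 oxygen is an acyloxy group (poorer still once FeBr3 binds the carbonyl), and the C1 and C3 substituents flanking C2–O twist ring A out of the C–O–C plane so that the oxygen p lone pair overlaps with ring B. Positional control on ring B is convergent, because C4' should react first to give 9, in which C2' and C6' are equivalent, and an ortho-first event leads to the same product 10. The end point is set by kinetics and stoichiometry, since every bromine already on ring B sits meta to the next site of attack and slows it markedly, so two equivalents of Br2 should be used up before C6' or ring A can compete.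

Step 6
Reactants: 10 3,6-dibromo-2-(2,4-dibromophenoxy)phenyl acetate
Product: 11 3,6-dibromo-2-(2,4-dibromophenoxy)phenol
Conditions: K2CO3 (1.5 equiv), MeOH, rt; 1 M HCl
Reagents that add atoms: none
Why: Base-mediated transesterification (methanolysis) of an aryl acetate is fast at room temperature because the brominated aryloxyphenoxide is a good leaving group, the four aryl bromides and the diaryl ether are inert under these conditions, and any O-to-O Smiles shift of ring B would be degenerate on the symmetric 3,6-dibromocatechol core.

Compound list
1 | 1,4-dibromo-2-fluorobenzene | Fc1cc(Br)ccc1Br | starting material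
2 | (3,6-dibromo-2-fluorophenyl)lithium | [Li]c1c(F)c(Br)ccc1Br | intermediate
3 | 3,6-dibromo-2-fluorobenzaldehyde | O=Cc1c(F)c(Br)ccc1Br | intermediate
4 | phenol | Oc1ccccc1 | starting material
5 | 3,6-dibromo-2-phenoxybenzaldehyde | O=Cc1c(Br)ccc(Br)c1Oc1ccccc1 | intermediate
6 | 3,6-dibromo-2-phenoxyphenyl formate | O=COc1c(Br)ccc(Br)c1Oc1ccccc1 | intermediate
7 | 3,6-dibromo-2-phenoxyphenol | Oc1c(Br)ccc(Br)c1Oc1ccccc1 | intermediate
8 | 3,6-dibromo-2-phenoxyphenyl acetate | CC(=O)Oc1c(Br)ccc(Br)c1Oc1ccccc1 | intermediate
9 | 3,6-dibromo-2-(4-bromophenoxy)phenyl acetate | CC(=O)Oc1c(Br)ccc(Br)c1Oc1ccc(Br)cc1 | intermediate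
10 | 3,6-dibromo-2-(2,4-dibromophenoxy)phenyl acetate | CC(=O)Oc1c(Br)ccc(Br)c1Oc1ccc(Br)cc1Br | intermediate
11 | 3,6-dibromo-2-(2,4-dibromophenoxy)phenol | Oc1c(Br)ccc(Br)c1Oc1ccc(Br)cc1Br | target

Total step count: 6
Longest linear sequence: 6 steps (1 to 11)

Steps most likely to fail

Step 5 (key step). The reaction may stall after the first bromination. It may run on to a third substitution at C6'. It may also leak into ring A at C4 or C5 if traces of water and HBr strip the acetate mask. The fallback brings ring B in already brominated, so no late electrophilic bromination is needed. It sets out from aldehyde 3, which is coupled with commercial 2,4-dibromophenol (K2CO3, DMF, 80 °C, nucleophilic aromatic substitution) to give 3,6-dibromo-2-(2,4-dibromophenoxy)benzaldehyde F1. Baeyer–Villiger oxidation with mCPBA in CH2Cl2 should give 3,6-dibromo-2-(2,4-dibromophenoxy)phenyl formate F2. Acid-catalysed methanolysis of F2 comes back to the route at target 11.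

Step 3. Ring A carries two bromines, so hydride migration may compete with aryl migration in the Criegee adduct and take the aldehyde to the carboxylic acid oxidation level. The fallback replaces the competing hydrogen by a methyl group, the poorest migrating group. It sets out from aldehyde 5. MeMgBr (THF, −78 °C to 0 °C) adds to give racemic 1-(3,6-dibromo-2-phenoxyphenyl)ethanol F3, and Dess–Martin periodinane oxidises it to 1-(3,6-dibromo-2-phenoxyphenyl)ethanone F4. Baeyer–Villiger oxidation of F4 follows, with CF3CO3H made from urea–H2O2 and (CF3CO)2O, buffered with Na2HPO4 in CH2Cl2, and it leaves aryl migration as the only productive path. The fallback comes back to the route directly at acetate 8, and step 4 is skipped.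

Step 1. Bromine migration around the ring (halogen dance), or loss of lithium halide to an aryne, may overtake trapping of the ortho-bromo aryllithium by the formamide. The fallback forms the ether bond first and catches the anion as it forms, with boron instead of carbon. It sets out from 1 and 4. K2CO3 in NMP at 170 °C should give 1,4-dibromo-2-phenoxybenzene F5, because fluoride is the only halide that leaves in an unactivated addition–elimination. Lithium diisopropylamide is then added to a THF solution of F5 and B(OiPr)3 at −78 °C (in situ quench), so that the C–H between the phenoxy group and bromine is removed and borylated at once. Aqueous acid then gives (3,6-dibromo-2-phenoxyphenyl)boronic acid F6. Oxidation with H2O2 and NaOH in THF at 0 °C turns C–B into C–O and comes back to the route at phenol 7, so steps 2 and 3 are not needed.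

Further compounds
F1 | step 5 | 3,6-dibromo-2-(2,4-dibromophenoxy)benzaldehyde | O=Cc1c(Br)ccc(Br)c1Oc1ccc(Br)cc1Br
F2 | step 5 | 3,6-dibromo-2-(2,4-dibromophenoxy)phenyl formate | O=COc1c(Br)ccc(Br)c1Oc1ccc(Br)cc1Br
F3 | step 3 | racemic 1-(3,6-dibromo-2-phenoxyphenyl)ethanol | CC(O)c1c(Br)ccc(Br)c1Oc1ccccc1
F4 | step 3 | 1-(3,6-dibromo-2-phenoxyphenyl)ethanone | CC(=O)c1c(Br)ccc(Br)c1Oc1ccccc1
F5 | step 1 | 1,4-dibromo-2-phenoxybenzene | Brc1ccc(Br)c(Oc2ccccc2)c1
F6 | step 1 | (3,6-dibromo-2-phenoxyphenyl)boronic acid | OB(O)c1c(Br)ccc(Br)c1Oc1ccccc1
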